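The data stem from a simulated flask on assumed constants; noise was put on by code.

Follow the partner through the flask, drop by drop, and you can say where it stops.

| flask | left-handed substrate | right-handed substrate | partner | protic impurity | free catalyst | remark | time |
|---|---|---|---|---|---|---|---|
| delta | 39 mM | 39 mM | 46.8 mM (fed, over 3.0 h) | 39 mM | 39 µM | the very flask that is asked about, followed so far |  |
| epsilon | 39 mM | 39 mM | 46.8 mM (fed, over 3.0 h) | 20 mM | 39 µM | run made earlier |  |
| flask | 39 mM | 39 mM | 46.8 mM (fed, over 3.0 h) | 39.0 mM | 39 µM |  | 12 h |

| run | time / h | left-handed substrate / % | right-handed substrate / % |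
|---|---|---|---|
| delta | 1.50 | 38.0 | 43.5 |
| delta | 3.00 | 26.5 | 36.9 |
| delta | 5.00 | 21.1 | 35.5 |
| delta | 6.00 | 18.4 | 31.9 |
| epsilon | 3.00 | 26.4 | 37.8 |
| epsilon | 6.00 | 19.2 | 32.4 |
| epsilon | 10.0 | 16.4 | 30.2 |
| epsilon | 12.0 | 14.6 | 28.7 |

(readings scatter by 1 percentage point)

- free catalyst is single-handed; left-handed substrate and right-handed substrate are mirror images of each other, charged as a racemate, each of them at the stated concentration
- the numbers in the tables scatter by 1 percentage point (one standard deviation)
- on the list of suspects stand: partner + free catalyst + left-handed substrate -> free catalyst + left-handed product; partner + free catalyst + right-handed substrate -> free catalyst + right-handed product; free catalyst <-> dormant form; 2 free catalyst -> spent catalyst; partner + protic impurity -> quenched reagent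
- an excess is below zero if the other one leads

* part of the left-handed substrate and right-handed substrate charged together that has reacted at 12 h
* excess of left-handed product over right-handed product in the product at 12 h
* excess of right-handed substrate over left-handed substrate among what is left of the two at 12 h

- Each turn of either substrate on the list of suspects takes one partner. The charge of 46.8 mM stands below the 78.0 mM of the two substrates together, so partner is the limiting reagent and conversion has a ceiling of 60.0 %.
- First instants: partner arrives at 15.6 mM h⁻¹ and meets both substrates at full strength. By 1.50 h, half of the feed is in, worth 30.0 % of the substrates, but the delta readings show less reacted, 18.5 %, so partner is building up.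
- Middle: when the feed ends at 3.00 h, delta has reached 36.6 % against the 60.0 % fed. That leaves a gap of 23 percentage points between the partner fed and the substrate reacted.
- End: the ceiling now needs a small correction. Epsilon, with 20 mM of protic impurity, reads 56.7 % at 12.0 h, leaving 3.3 points. This is the shortfall, the points of conversion between the ceiling and a run's last reading.
- My reckoning counts that whole shortfall as partner quenched by the impurity and scales it by the impurity ratio, 1.95. That gives 6.4 points, so 53.6 % at 12 h. Each reading scatters by 1 point, so this figure is rough.
- The forecast says 56 % (53 % to 59 %), with excesses of 24.7 % (23 % to 27 %) in the product and 31.4 % (27.5 % to 35 %) in the substrate. It holds that “quenching is slow next to the catalysed reaction”, and its conversion stands above mine.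
- The flask gives 53.5 %, 26.0 % and 29.9 %, each inside the forecast's range.

    partner + free catalyst + left-handed substrate → free catalyst + left-handed product (k = 1.40 × 10⁶ M⁻² h⁻¹)
    partner + free catalyst + right-handed substrate → free catalyst + right-handed product (k = 6.30 × 10⁵ M⁻² h⁻¹)
    free catalyst ⇌ dormant form (K = 3.00, k = 0.470 h⁻¹)
    2 free catalyst → spent catalyst (k = 3000 M⁻¹ h⁻¹)
    partner + protic impurity → quenched reagent (k = 1.60 M⁻¹ h⁻¹)

- At 12 h the flask has a shortfall of 6.5 points, with 4.20 mM of quenched reagent formed and 1.91 % of the partner charge left, less than the 60 % of the right-handed substrate charge left. Now take the neighbour charged with 160 mM of protic impurity, its ceiling still 60.0 %. Scaling the shortfall by 8.00 gives 26 points, so 33.6 %. That neighbour reaches more than this figure, 44.5 %, with 12.0 mM of quenched reagent, worth 15 points of conversion.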